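The α-methylene-γ-butyrolactone ring (C1, C2, C15, C16, O) is read as an allene (C1=C15=C17), CO2 (C16) and an aldehyde (C2=O); cembrane numbering: C1 ring-fusion CH, C2 O–CH, C3 CHOAc, C15 α-carbon, C16 C=O, C17 =CH2. A nickel(0)-mediated three-component carboxylative macrocyclisation of acyclic allenyl aldehyde 18 forms C15–C16 and C1–C2 in one flask, closes the 14-membered carbocycle and the cis-fused lactone, and sets C1 and C2. Precursor 18 already holds the epoxide, the tertiary carbinol, the E-alkene and C4, and carries C3 as the epimeric PMB ether so that Cornforth control sets C2; C3 is inverted last by Mitsunobu acetylation. Both halves of 18 derive from one Sharpless epoxy alcohol.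

Key step: step 15

Remark: pent-1-en-4-yne, ethynyltrimethylsilane and (E)-3-iodoprop-2-en-1-ol are taken as purchased.

Step 1
Reactants: 1 pent-1-en-4-yne
Product: 2 (2E)-3-methylhexa-2,5-dien-1-ol
Conditions: Me3Al, Cp2ZrCl2 (cat.), CH2Cl2, 0 °C → rt; volatiles removed; n-BuLi, THF, −78 °C; (CH2O)n, rt; aq. Rochelle salt
Reagents that add atoms: trimethylaluminium C[Al](C)C; paraformaldehyde (as formaldehyde) C=O
Why: Zr-catalysed syn-methylalumination of the terminal alkyne (Negishi carboalumination) places Al on the terminal carbon cis to the new methyl, and the derived alanate adds to formaldehyde with retention, so the E-trisubstituted alkene is set here.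

Step 2
Reactants: 2 (2E)-3-methylhexa-2,5-dien-1-ol
Product: 3 [(2R,3R)-3-methyl-3-(prop-2-en-1-yl)oxiran-2-yl]methanol
Conditions: Ti(Oi-Pr)4 (10 mol %), D-(−)-diethyl tartrate (12 mol %), t-BuOOH, 4 Å MS, CH2Cl2, −20 °C
Reagents that add atoms: tert-butyl hydroperoxide CC(C)(C)OO
Why: Sharpless asymmetric epoxidation of a 3,3-disubstituted E-allylic alcohol, in which D-(−)-tartrate should set both epoxide centres as (2R,3R); the unfunctionalised terminal alkene is untouched.

Step 3
Reactants: 3 [(2R,3R)-3-methyl-3-(prop-2-en-1-yl)oxiran-2-yl]methanol; 4 ethynyltrimethylsilane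
Product: 6 trimethyl{3-[(2R,3R)-3-methyl-3-(prop-2-en-1-yl)oxiran-2-yl]prop-1-yn-1-yl}silane, via epoxy triflate 5 (not isolated)
Conditions: Tf2O, 2,6-lutidine, CH2Cl2, −78 °C; then TMSC≡CLi (from 4, n-BuLi), THF/DMPU, −78 → −20 °C
Reagents that add atoms: none
Why: The primary triflate is displaced by the lithium acetylide (SN2) at low temperature without Lewis acid, conditions under which the trisubstituted epoxide should not open; no stereocentre is touched.

Step 4
Reactants: 3 [(2R,3R)-3-methyl-3-(prop-2-en-1-yl)oxiran-2-yl]methanol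
Product: 7 (2S,3R)-2-(iodomethyl)-3-methyl-3-(prop-2-en-1-yl)oxirane
Conditions: I2, PPh3, imidazole, CH2Cl2, 0 °C
Reagents that add atoms: iodine II
Why: Garegg–Samuelsson (Appel-type) iodination of the primary alcohol; the change of descriptor at C2 is formal only (CIP priority of CH2I).

Step 5
Reactants: 7 (2S,3R)-2-(iodomethyl)-3-methyl-3-(prop-2-en-1-yl)oxirane
Product: 8 (3R)-3-methylhexa-1,5-dien-3-ol
Conditions: Zn dust, EtOH, reflux
Reagents that add atoms: none
Why: Zinc inserts into the C–I bond and the β-alkoxy organozinc eliminates with opening of the epoxide (reductive fragmentation of a 2,3-epoxy iodide), which unveils the vinyl group and keeps the C–O bond of the tertiary centre, so (R) is retained.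

Step 6
Reactants: 8 (3R)-3-methylhexa-1,5-dien-3-ol; 9 (2E)-3-iodoprop-2-en-1-ol
Product: 10 (2E,7R)-7-methylnona-2,8-diene-1,7-diol
Conditions: 9-BBN (2.2 equiv), THF, 0 °C → rt; then 9, PdCl2(dppf) (5 mol %), AsPh3, Cs2CO3, DMF/H2O, rt
Reagents that add atoms: none
Why: 9-BBN should hydroborate the unhindered allyl terminus in preference to the vinyl group on the quaternary carbinol carbon, and the B-alkyl Suzuki–Miyaura coupling proceeds with retention of the E-geometry of the vinyl iodide.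

Step 7
Reactants: 10 (2E,7R)-7-methylnona-2,8-diene-1,7-diol
Product: 11 [(2R,3R)-3-[(4R)-4-hydroxy-4-methylhex-5-en-1-yl]oxiran-2-yl]methanol
Conditions: Ti(Oi-Pr)4, D-(−)-diethyl tartrate, t-BuOOH, 4 Å MS, CH2Cl2, −20 °C
Reagents that add atoms: tert-butyl hydroperoxide CC(C)(C)OO
Why: Sharpless asymmetric epoxidation of the primary E-allylic alcohol, with D-(−)-tartrate giving the (2R,3R)-epoxide; the tertiary vinyl carbinol is a very slow substrate and should not compete.

Step 8
Reactants: 11 [(2R,3R)-3-[(4R)-4-hydroxy-4-methylhex-5-en-1-yl]oxiran-2-yl]methanol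
Product: 12 (2S,3S,7R)-3,7-dimethylnon-8-ene-1,2,7-triol
Conditions: Me3Al (4 equiv), CH2Cl2/hexane, −20 → 0 °C; aq. Rochelle salt
Reagents that add atoms: trimethylaluminium C[Al](C)C
Why: Organoaluminium opening of a 2,3-epoxy alcohol: the aluminium alkoxide delivers methyl to C3 with inversion, which sets the methyl-bearing centre as (3S) and leaves the C2–O bond untouched, giving the anti 2-hydroxy-3-methyl pattern.

Step 9
Reactants: 12 (2S,3S,7R)-3,7-dimethylnon-8-ene-1,2,7-triol
Product: 13 (3R,7S)-7-[(4S)-2-(4-methoxyphenyl)-1,3-dioxolan-4-yl]-3-methyloct-1-en-3-ol (acetal carbon as a mixture)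
Conditions: 4-MeOC6H4CH(OMe)2, PPTS (cat.), CH2Cl2, rt
Reagents that add atoms: 4-methoxybenzaldehyde dimethyl acetal COc1ccc(cc1)C(OC)OC
Why: Acid-catalysed transacetalisation engages only the 1,2-diol as the five-membered p-methoxybenzylidene acetal; the tertiary alcohol cannot take part.

Step 10
Reactants: 13 (3R,7S)-7-[(4S)-2-(4-methoxyphenyl)-1,3-dioxolan-4-yl]-3-methyloct-1-en-3-ol
Product: 14 (2S,3S,7R)-2-[(4-methoxyphenyl)methoxy]-3,7-dimethylnon-8-ene-1,7-diol
Conditions: DIBAL-H (4 equiv), CH2Cl2, −78 → 0 °C; aq. Rochelle salt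
Reagents that add atoms: none
Why: Reductive acetal opening: DIBAL-H coordinates the less hindered primary oxygen and cleaves that C–O bond, leaving the PMB group on the secondary oxygen and freeing the primary alcohol.

Step 11
Reactants: 14 (2S,3S,7R)-2-[(4-methoxyphenyl)methoxy]-3,7-dimethylnon-8-ene-1,7-diol; 6 trimethyl{3-[(2R,3R)-3-methyl-3-(prop-2-en-1-yl)oxiran-2-yl]prop-1-yn-1-yl}silane
Product: 15 (2S,3S,7R,8E)-2-[(4-methoxyphenyl)methoxy]-3,7-dimethyl-10-[(2R,3R)-2-methyl-3-[3-(trimethylsilyl)prop-2-yn-1-yl]oxiran-2-yl]dec-8-ene-1,7-diol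
Conditions: Hoveyda–Grubbs II catalyst (5 mol %), 6 (3 equiv), CH2Cl2, 40 °C
Reagents that add atoms: none
Why: Olefin cross-metathesis between a type II olefin (free tertiary allylic alcohol) and a type I allyl group should favour the cross product and, because of the quaternary allylic centre, the E-alkene; the silyl-capped alkyne and the epoxide are expected to be spectators.

Step 12
Reactants: 15 (2S,3S,7R,8E)-2-[(4-methoxyphenyl)methoxy]-3,7-dimethyl-10-[(2R,3R)-2-methyl-3-[3-(trimethylsilyl)prop-2-yn-1-yl]oxiran-2-yl]dec-8-ene-1,7-diol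
Product: 16 (2S,3S,7R,8E)-2-[(4-methoxyphenyl)methoxy]-3,7-dimethyl-10-[(2R,3R)-2-methyl-3-(prop-2-yn-1-yl)oxiran-2-yl]dec-8-ene-1,7-diol
Conditions: K2CO3, MeOH, rt
Reagents that add atoms: none
Why: Methanolysis of the alkynyl C–Si bond; no other group is labile under these conditions.

Step 13
Reactants: 16 (2S,3S,7R,8E)-2-[(4-methoxyphenyl)methoxy]-3,7-dimethyl-10-[(2R,3R)-2-methyl-3-(prop-2-yn-1-yl)oxiran-2-yl]dec-8-ene-1,7-diol
Product: 17 (2S,3S,7R,8E)-10-[(2R,3R)-3-(buta-2,3-dien-1-yl)-2-methyloxiran-2-yl]-2-[(4-methoxyphenyl)methoxy]-3,7-dimethyldec-8-ene-1,7-diol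
Conditions: (CH2O)n, CuI, Cy2NH, 1,4-dioxane, reflux
Reagents that add atoms: paraformaldehyde (as formaldehyde) C=O
Why: Crabbé homologation: the copper-catalysed Mannich reaction gives the propargylic amine, which undergoes a 1,5-hydride shift and fragmentation to the terminal allene and an imine; alcohols and the epoxide are tolerated.

Step 14
Reactants: 17 (2S,3S,7R,8E)-10-[(2R,3R)-3-(buta-2,3-dien-1-yl)-2-methyloxiran-2-yl]-2-[(4-methoxyphenyl)methoxy]-3,7-dimethyldec-8-ene-1,7-diol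
Product: 18 (2S,3S,7R,8E)-10-[(2R,3R)-3-(buta-2,3-dien-1-yl)-2-methyloxiran-2-yl]-7-hydroxy-2-[(4-methoxyphenyl)methoxy]-3,7-dimethyldec-8-enal
Conditions: Dess–Martin periodinane, NaHCO3, CH2Cl2, 0 °C → rt; used at once
Reagents that add atoms: none
Why: Dess–Martin oxidation converts only the primary alcohol (the tertiary one cannot be oxidised), and the buffered, non-basic conditions should preserve the α-alkoxy stereocentre.

Step 15
Reactants: 18 (2S,3S,7R,8E)-10-[(2R,3R)-3-(buta-2,3-dien-1-yl)-2-methyloxiran-2-yl]-7-hydroxy-2-[(4-methoxyphenyl)methoxy]-3,7-dimethyldec-8-enal; 19 carbon dioxide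
Product: 22 (1S,2R,3S,4S,8R,9E,12R,13R)-12,13-epoxy-8-hydroxy-3-[(4-methoxyphenyl)methoxy]cembra-9,15(17)-dien-16,2-olide, via nickelalactone 20 (not isolated), via seco hydroxy acid 21 (not isolated)
Conditions: Ni(cod)2 (1.1 equiv), DBU (2.2 equiv), CO2 (1 atm), THF, 0 °C; then dilution to 1 mM, 40 °C; then AcOH, rt
Reagents that add atoms: none
Why: Proposed new method: Ni(0)/DBU should couple the terminal C15=C17 π-bond of the allene with CO2 by oxidative cyclisation (C15–C16 bond at the central allene carbon) to the five-membered nickelalactone 20, whose σ-allyl unit (Ni–C17H2–C15=C1H–, chain cis to the CH2Ni carbon) then adds through C1 to the tethered aldehyde carbon C2 in a six-membered chair (SE2′), and acidification lets the C2 hydroxyl close onto the C16 carboxyl; the closest known reaction type is the intermolecular nickel(0)-mediated sequential coupling of terminal allenes, CO2 and aryl aldehydes, extended here to an aliphatic α-alkoxy aldehyde and to an intramolecular 14-ring closure. The carbocycle closes by 14-exo-trig carbonyl allylation and the lactone by 5-exo-trig acyl substitution. C1 is set relative to C2 by the Zimmerman–Traxler chair with the Z-configured allylnickel fixed by the nickelacycle (syn adduct, hence the cis-fused lactone), and C2 is set by the C3 stereocentre through Cornforth/polar Felkin–Anh addition anti to the C3–OPMB bond, which is why C3 is carried as (S). The step needs CO2 capture ahead of any allene–aldehyde coupling (CO2-saturated solution at 0 °C), attack through the substituted allyl terminus (nickel on the unsubstituted carbon) and ring closure ahead of oligomerisation (high dilution before warming). The epoxide, the tertiary carbinol and the E-alkene are not expected to react with the nickel(II) allyl.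

Step 16
Reactants: 22 (1S,2R,3S,4S,8R,9E,12R,13R)-12,13-epoxy-8-hydroxy-3-[(4-methoxyphenyl)methoxy]cembra-9,15(17)-dien-16,2-olide
Product: 23 (1S,2R,3S,4S,8R,9E,12R,13R)-12,13-epoxy-3,8-dihydroxycembra-9,15(17)-dien-16,2-olide
Conditions: DDQ, CH2Cl2/pH 7 buffer, 0 °C
Reagents that add atoms: none
Why: Oxidative cleavage of the electron-rich benzyl ether by DDQ through the oxocarbenium ion; the neutral buffered medium should spare the epoxide, the lactone and the tertiary allylic alcohol.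

Step 17
Reactants: 23 (1S,2R,3S,4S,8R,9E,12R,13R)-12,13-epoxy-3,8-dihydroxycembra-9,15(17)-dien-16,2-olide
Product: 24 CNP0202356.3, (1S,2R,3R,4S,8R,9E,12R,13R)-3-acetoxy-12,13-epoxy-8-hydroxycembra-9,15(17)-dien-16,2-olide
Conditions: PPh3, DIAD, AcOH, toluene, 0 °C → rt
Reagents that add atoms: acetic acid CC(=O)O
Why: Mitsunobu reaction: the C3 oxyphosphonium ion is displaced by acetate with inversion, converting (3S) into the required (3R) acetate; the tertiary alcohol does not react.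

Compound list
1 | pent-1-en-4-yne | C=CCC#C | starting material
2 | (2E)-3-methylhexa-2,5-dien-1-ol | C=CC/C(C)=C/CO | intermediate
3 | [(2R,3R)-3-methyl-3-(prop-2-en-1-yl)oxiran-2-yl]methanol | C=CC[C@@]1(C)O[C@@H]1CO | intermediate
4 | ethynyltrimethylsilane | C#C[Si](C)(C)C | starting material
5 | [(2R,3R)-3-methyl-3-(prop-2-en-1-yl)oxiran-2-yl]methyl trifluoromethanesulfonate | C=CC[C@@]1(C)O[C@@H]1COS(=O)(=O)C(F)(F)F | intermediate
6 | trimethyl{3-[(2R,3R)-3-methyl-3-(prop-2-en-1-yl)oxiran-2-yl]prop-1-yn-1-yl}silane | C=CC[C@@]1(C)O[C@@H]1CC#C[Si](C)(C)C | intermediate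
7 | (2S,3R)-2-(iodomethyl)-3-methyl-3-(prop-2-en-1-yl)oxirane | C=CC[C@@]1(C)O[C@@H]1CI | intermediate
8 | (3R)-3-methylhexa-1,5-dien-3-ol | C=CC[C@@](C=C)(C)O | intermediate
9 | (2E)-3-iodoprop-2-en-1-ol | OC/C=C/I | starting material
10 | (2E,7R)-7-methylnona-2,8-diene-1,7-diol | OC/C=C/CCC[C@@](C=C)(C)O | intermediate
11 | [(2R,3R)-3-[(4R)-4-hydroxy-4-methylhex-5-en-1-yl]oxiran-2-yl]methanol | OC[C@H]1O[C@@H]1CCC[C@@](C=C)(C)O | intermediate
12 | (2S,3S,7R)-3,7-dimethylnon-8-ene-1,2,7-triol | OC[C@@H](O)[C@@H](C)CCC[C@@](C=C)(C)O | intermediate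
13 | (3R,7S)-7-[(4S)-2-(4-methoxyphenyl)-1,3-dioxolan-4-yl]-3-methyloct-1-en-3-ol | COc1ccc(cc1)C1OC[C@@H](O1)[C@@H](C)CCC[C@@](C=C)(C)O | intermediate
14 | (2S,3S,7R)-2-[(4-methoxyphenyl)methoxy]-3,7-dimethylnon-8-ene-1,7-diol | OC[C@@H](OCc1ccc(OC)cc1)[C@@H](C)CCC[C@@](C=C)(C)O | intermediate
15 | (2S,3S,7R,8E)-2-[(4-methoxyphenyl)methoxy]-3,7-dimethyl-10-[(2R,3R)-2-methyl-3-[3-(trimethylsilyl)prop-2-yn-1-yl]oxiran-2-yl]dec-8-ene-1,7-diol | OC[C@@H](OCc1ccc(OC)cc1)[C@@H](C)CCC[C@@](C)(O)/C=C/C[C@@]1(C)O[C@@H]1CC#C[Si](C)(C)C | intermediate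
16 | (2S,3S,7R,8E)-2-[(4-methoxyphenyl)methoxy]-3,7-dimethyl-10-[(2R,3R)-2-methyl-3-(prop-2-yn-1-yl)oxiran-2-yl]dec-8-ene-1,7-diol | OC[C@@H](OCc1ccc(OC)cc1)[C@@H](C)CCC[C@@](C)(O)/C=C/C[C@@]1(C)O[C@@H]1CC#C | intermediate
17 | (2S,3S,7R,8E)-10-[(2R,3R)-3-(buta-2,3-dien-1-yl)-2-methyloxiran-2-yl]-2-[(4-methoxyphenyl)methoxy]-3,7-dimethyldec-8-ene-1,7-diol | OC[C@@H](OCc1ccc(OC)cc1)[C@@H](C)CCC[C@@](C)(O)/C=C/C[C@@]1(C)O[C@@H]1CC=C=C | intermediate
18 | (2S,3S,7R,8E)-10-[(2R,3R)-3-(buta-2,3-dien-1-yl)-2-methyloxiran-2-yl]-7-hydroxy-2-[(4-methoxyphenyl)methoxy]-3,7-dimethyldec-8-enal | O=C[C@@H](OCc1ccc(OC)cc1)[C@@H](C)CCC[C@@](C)(O)/C=C/C[C@@]1(C)O[C@@H]1CC=C=C | intermediate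
19 | carbon dioxide | O=C=O | starting material
20 | nickelalactone from the allene of 18 and CO2 (1-oxa-2-nickelacyclopentan-5-one carrying the exocyclic alkylidene on C4, side chain cis to the Ni–CH2 carbon; DBU ligands on nickel not drawn) | O=C[C@@H](OCc1ccc(OC)cc1)[C@@H](C)CCC[C@@](C)(O)/C=C/C[C@@]1(C)O[C@@H]1C/C=C1\C[Ni]OC1=O | intermediate
21 | 2-[(1S,2R,3S,4S,8R,9E,12R,13R)-12,13-epoxy-2,8-dihydroxy-3-[(4-methoxyphenyl)methoxy]-4,8,12-trimethylcyclotetradec-9-en-1-yl]prop-2-enoic acid | C=C(C(=O)O)[C@H]1[C@@H](O)[C@@H](OCc2ccc(OC)cc2)[C@@H](C)CCC[C@@](C)(O)/C=C/C[C@@]2(C)O[C@@H]2C1 | intermediate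
22 | (1S,2R,3S,4S,8R,9E,12R,13R)-12,13-epoxy-8-hydroxy-3-[(4-methoxyphenyl)methoxy]cembra-9,15(17)-dien-16,2-olide | C=C1C(=O)O[C@H]2[C@@H](OCc4ccc(OC)cc4)[C@@H](C)CCC[C@@](C)(O)/C=C/C[C@@]3(C)O[C@@H]3C[C@@H]12 | intermediate
23 | (1S,2R,3S,4S,8R,9E,12R,13R)-12,13-epoxy-3,8-dihydroxycembra-9,15(17)-dien-16,2-olide | C=C1C(=O)O[C@H]2[C@@H](O)[C@@H](C)CCC[C@@](C)(O)/C=C/C[C@@]3(C)O[C@@H]3C[C@@H]12 | intermediate
24 | CNP0202356.3, (1S,2R,3R,4S,8R,9E,12R,13R)-3-acetoxy-12,13-epoxy-8-hydroxycembra-9,15(17)-dien-16,2-olide | C=C1C(=O)O[C@H]2[C@H](OC(C)=O)[C@@H](C)CCC[C@@](C)(O)/C=C/C[C@@]3(C)O[C@@H]3C[C@@H]12 | target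

Total step count: 17. Longest linear sequence: 16 steps (steps 1, 2, 4–17); step 3 is the side branch.

Steps most likely to fail

1. Step 15 (proposed new method). Oligomerisation may outrun the 14-ring closure, DBU may epimerise the α-alkoxy aldehyde before it is trapped, and facial selectivity may erode in a macrocyclic transition state. The fallback sets out from 6 and 14 and comes back at 22, using the established chromium-mediated closure of an allylic bromide onto an aldehyde. K2CO3/MeOH on 6 gives the enyne epoxide F1. n-BuLi, then methyl chloroformate, gives the ynoate F2. DIBAL-H/HMPA hydroalumination and trapping of the α-alumino enoate with formaldehyde gives the 2-(hydroxymethyl)enoate F3. CBr4/PPh3 gives the allylic bromide F4. Cross-metathesis of F4 with 14, as in step 11, gives the bromo ester diol F5. Dess–Martin oxidation gives the bromo aldehyde F6. CrCl2 in THF at high dilution (intramolecular Nozaki–Hiyama allylation) should give the cis-hydroxy ester, which lactonises on mild acid work-up to 22.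

2. Step 17. Displacement at C3 may be too slow because the carbon is flanked by the lactone carbinol and the methyl-branched C4, so elimination or recovery of 23 may dominate. The fallback sets out from 23 and comes back at 24. Dess–Martin oxidation gives the C3 ketone F7. Luche reduction (NaBH4, CeCl3, MeOH, −78 °C), with hydride adding anti to the C2–O bond (polar Felkin–Anh), should give the (3R)-alcohol F8 without touching the α-methylene lactone. Ac2O, pyridine and catalytic DMAP at 0 °C acetylate the secondary hydroxyl in the presence of the tertiary one to give 24.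

3. Step 11. The silyl alkyne may sequester the ruthenium carbene (enyne metathesis), or homodimerisation of 6 may outrun cross-coupling with the hindered carbinol. The fallback sets out from 13 and 3 and comes back at 15. Cross-metathesis of acetal 13 with epoxy alcohol 3, with no alkyne present, gives the acetal diol F9. Tf2O/2,6-lutidine at −78 °C on the primary hydroxyl, then lithium (trimethylsilyl)acetylide, gives the silyl alkyne acetal F10. DIBAL-H opens the acetal as in step 10 to give 15.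

Further compounds
F1 | step 15 | (2R,3R)-2-methyl-2-(prop-2-en-1-yl)-3-(prop-2-yn-1-yl)oxirane | C=CC[C@@]1(C)O[C@@H]1CC#C
F2 | step 15 | methyl 4-[(2R,3R)-3-methyl-3-(prop-2-en-1-yl)oxiran-2-yl]but-2-ynoate | C=CC[C@@]1(C)O[C@@H]1CC#CC(=O)OC
F3 | step 15 | methyl (2Z)-2-(hydroxymethyl)-4-[(2R,3R)-3-methyl-3-(prop-2-en-1-yl)oxiran-2-yl]but-2-enoate | C=CC[C@@]1(C)O[C@@H]1C/C=C(/CO)C(=O)OC
F4 | step 15 | methyl (2E)-2-(bromomethyl)-4-[(2R,3R)-3-methyl-3-(prop-2-en-1-yl)oxiran-2-yl]but-2-enoate | C=CC[C@@]1(C)O[C@@H]1C/C=C(/CBr)C(=O)OC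
F5 | step 15 | cross-metathesis product of F4 and 14: methyl (2E)-2-(bromomethyl)-4-[(2R,3R)-3-[(2E,4R,8S,9S)-4,10-dihydroxy-9-[(4-methoxyphenyl)methoxy]-4,8-dimethyldec-2-en-1-yl]-3-methyloxiran-2-yl]but-2-enoate | OC[C@@H](OCc1ccc(OC)cc1)[C@@H](C)CCC[C@@](C)(O)/C=C/C[C@@]1(C)O[C@@H]1C/C=C(/CBr)C(=O)OC
F6 | step 15 | aldehyde from F5: methyl (2E)-2-(bromomethyl)-4-[(2R,3R)-3-[(2E,4R,8S,9S)-4-hydroxy-9-[(4-methoxyphenyl)methoxy]-4,8-dimethyl-10-oxodec-2-en-1-yl]-3-methyloxiran-2-yl]but-2-enoate | O=C[C@@H](OCc1ccc(OC)cc1)[C@@H](C)CCC[C@@](C)(O)/C=C/C[C@@]1(C)O[C@@H]1C/C=C(/CBr)C(=O)OC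
F7 | step 17 | (1S,2R,4S,8R,9E,12R,13R)-12,13-epoxy-8-hydroxy-3-oxocembra-9,15(17)-dien-16,2-olide | C=C1C(=O)O[C@H]2C(=O)[C@@H](C)CCC[C@@](C)(O)/C=C/C[C@@]3(C)O[C@@H]3C[C@@H]12
F8 | step 17 | (1S,2R,3R,4S,8R,9E,12R,13R)-12,13-epoxy-3,8-dihydroxycembra-9,15(17)-dien-16,2-olide | C=C1C(=O)O[C@H]2[C@H](O)[C@@H](C)CCC[C@@](C)(O)/C=C/C[C@@]3(C)O[C@@H]3C[C@@H]12
F9 | step 11 | (1E,3R,7S)-1-[(2R,3R)-3-(hydroxymethyl)-2-methyloxiran-2-yl]methyl-substituted alkene: (2E,4R,8S)-1-[(2R,3R)-3-(hydroxymethyl)-2-methyloxiran-2-yl]-8-[(4S)-2-(4-methoxyphenyl)-1,3-dioxolan-4-yl]-4-methylnon-2-en-4-ol | COc1ccc(cc1)C1OC[C@@H](O1)[C@@H](C)CCC[C@@](C)(O)/C=C/C[C@@]1(C)O[C@@H]1CO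
F10 | step 11 | (2E,4R,8S)-8-[(4S)-2-(4-methoxyphenyl)-1,3-dioxolan-4-yl]-4-methyl-1-[(2R,3R)-2-methyl-3-[3-(trimethylsilyl)prop-2-yn-1-yl]oxiran-2-yl]non-2-en-4-ol | COc1ccc(cc1)C1OC[C@@H](O1)[C@@H](C)CCC[C@@](C)(O)/C=C/C[C@@]1(C)O[C@@H]1CC#C[Si](C)(C)C
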